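**Plan**
1. Retrosynthesis: the first cut is C10–C11 (methyl-bearing dienyl carbon to carbinol carbon), giving a C1–C10 enyne ester and a C11–C21 aldehyde. Further cuts: C17–C18 (Suzuki), C12–C13 (Claisen) and C14–C15 (Evans aldol) in the aldehyde; C8–C9 (Sonogashira), C7=C8 (Takai) and C4–C5 (vinylogous Mukaiyama aldol) in the enyne.
2. Enabling feature: the acyclic (E)-2-methyl-1,3-dienyl carbinol C11(OH)–C10(CH3)=C9–C8=C7 is the retron of an alkyne + aldehyde reductive coupling, and the C7=C8 alkene beside the alkyne steers nickel. The only ring, the 2-methyloxazole (O1, C2, N3, C4, C5), is bought intact and is never formed or opened.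
3. Forward: oxazole aldehyde → dienylboronate; propargyl alcohol → iodoenal → aldol → ketoester → anti-diol → bis-silyl iodide → Suzuki → aldehyde 19; Roche ester → vinylogous aldol → Takai → Sonogashira → enyne 32; nickel coupling of 32 with 19; oxidation and CBS reduction; desilylation; saponification.
4. Stereochemistry: C6 from the (R)-Roche ester; C5 by Felkin addition; C14 and C15 from the (R)-benzyloxazolidinone; C13 by hydroxyl-directed anti reduction; C11 by (S)-CBS reduction after both epimers are converged to one dienone. Alkene geometry comes from a stabilised Wittig reaction, Cr(II) olefinations, carboalumination and the cis hydrometalation of the nickel step.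

Key step: step 21

Assumption: the nickel coupling is not expected to control C11, so 34 is carried as the pair of C11 epimers (SMILES without a descriptor at C11) until steps 22 and 23; compounds 1, 2, 9 and Cl2CHBpin are taken as catalogue compounds.

**Step 1**
Reactants: 1 2-methyl-1,3-oxazole-4-carbaldehyde; 2 2-(triphenylphosphoranylidene)propanal
Product: 3 (E)-2-methyl-3-(2-methyl-1,3-oxazol-4-yl)prop-2-enal
Conditions: toluene, 90 °C
Reagents that add atoms: none
Why: Wittig olefination with a stabilised formyl ylide should give the E trisubstituted enal (oxazole trans to CHO) under thermodynamic control.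

**Step 2**
Reactants: 3 (E)-2-methyl-3-(2-methyl-1,3-oxazol-4-yl)prop-2-enal
Product: 4 2-[(1E,3E)-3-methyl-4-(2-methyl-1,3-oxazol-4-yl)buta-1,3-dien-1-yl]-4,4,5,5-tetramethyl-1,3,2-dioxaborolane
Conditions: Cl2CHBpin, CrCl2, LiI, THF, rt
Reagents that add atoms: 2-(dichloromethyl)-4,4,5,5-tetramethyl-1,3,2-dioxaborolane, ClC(Cl)B1OC(C)(C)C(C)(C)O1
Why: Takai–Utimoto boryl olefination, in which the gem-dichromium reagent made in situ adds to the aldehyde and eliminates to the E alkenylboronate, a reaction that enals undergo.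

**Step 3**
Reactants: 5 prop-2-yn-1-ol
Product: 7 (E)-3-iodo-2-methylprop-2-en-1-ol, via alkenylalane 6 (not isolated)
Conditions: AlMe3 (3 equiv), Cp2ZrCl2 (0.25 equiv), CH2Cl2, 0 °C → rt; then I2, THF, −30 → 0 °C
Reagents that add atoms: trimethylaluminium, C[Al](C)C; iodine, II
Why: Negishi zirconium-catalysed carboalumination adds methyl (internal carbon) and aluminium cis across the alkyne, and iodinolysis with retention should give the E iodide.

**Step 4**
Reactants: 7 (E)-3-iodo-2-methylprop-2-en-1-ol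
Product: 8 (E)-3-iodo-2-methylprop-2-enal
Conditions: MnO2, CH2Cl2, rt; used directly
Reagents that add atoms: none
Why: MnO2 oxidation of an allylic alcohol stops at the aldehyde and leaves the alkene geometry untouched.

**Step 5**
Reactants: 9 (R)-4-benzyl-3-propanoyl-1,3-oxazolidin-2-one; 8 (E)-3-iodo-2-methylprop-2-enal
Product: 11 (R)-4-benzyl-3-[(2R,3R,4E)-3-hydroxy-5-iodo-2,4-dimethylpent-4-enoyl]-1,3-oxazolidin-2-one, via boron enolate 10 (not isolated)
Conditions: n-Bu2BOTf, i-Pr2NEt, CH2Cl2, 0 °C; then 8, −78 → 0 °C; pH 7 buffer, MeOH, H2O2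
Reagents that add atoms: none
Why: Evans syn aldol through the Z boron enolate and a Zimmerman–Traxler chair, in which the (R)-benzyl group shields one enolate face and so sets C14 and C15 (2R,3R, syn).

**Step 6**
Reactants: 11 (R)-4-benzyl-3-[(2R,3R,4E)-3-hydroxy-5-iodo-2,4-dimethylpent-4-enoyl]-1,3-oxazolidin-2-one
Product: 12 (2R,3R,4E)-3-hydroxy-5-iodo-N-methoxy-N,2,4-trimethylpent-4-enamide
Conditions: Me(MeO)NH·HCl, AlMe3, THF, −20 → 0 °C; aq. Rochelle salt
Reagents that add atoms: N,O-dimethylhydroxylamine hydrochloride, CNOC.Cl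
Why: Weinreb transamidation with the aluminium amide, assisted by the free β-hydroxyl, should release the auxiliary without touching C14.

**Step 7**
Reactants: 12 (2R,3R,4E)-3-hydroxy-5-iodo-N-methoxy-N,2,4-trimethylpent-4-enamide; 13 ethyl acetate
Product: 15 ethyl (4R,5R,6E)-5-hydroxy-7-iodo-4,6-dimethyl-3-oxohept-6-enoate, via lithium ester enolate 14 (not isolated)
Conditions: LDA (commercial solution, 4 equiv), 13 (4 equiv), THF, −78 °C; then 12, −78 → −40 °C; 1 M HCl quench
Reagents that add atoms: none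
Why: Claisen-type acylation of an ester enolate by a Weinreb amide, where the N-methoxy chelate prevents over-addition and the excess enolate covers the free hydroxyl.

**Step 8**
Reactants: 15 ethyl (4R,5R,6E)-5-hydroxy-7-iodo-4,6-dimethyl-3-oxohept-6-enoate
Product: 16 ethyl (3S,4S,5R,6E)-3,5-dihydroxy-7-iodo-4,6-dimethylhept-6-enoate
Conditions: Me4NBH(OAc)3, MeCN/AcOH 1:1, −30 °C
Reagents that add atoms: none
Why: Evans–Saksena reduction, in which the C15 hydroxyl binds boron and delivers hydride intramolecularly through a chair, should give the 13,15-anti diol (C13 S).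

**Step 9**
Reactants: 16 ethyl (3S,4S,5R,6E)-3,5-dihydroxy-7-iodo-4,6-dimethylhept-6-enoate
Product: 17 ethyl (3S,4S,5R,6E)-3,5-bis[(tert-butyldimethylsilyl)oxy]-7-iodo-4,6-dimethylhept-6-enoate
Conditions: TBSOTf (2.5 equiv), 2,6-lutidine, CH2Cl2, −78 → 0 °C
Reagents that add atoms: tert-butyldimethylsilyl triflate, CC(C)(C)[Si](C)(C)OS(=O)(=O)C(F)(F)F
Why: silyl triflate with a hindered base silylates both secondary alcohols, including the hindered allylic one, without β-elimination.

**Step 10**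
Reactants: 17 ethyl (3S,4S,5R,6E)-3,5-bis[(tert-butyldimethylsilyl)oxy]-7-iodo-4,6-dimethylhept-6-enoate; 4 2-[(1E,3E)-3-methyl-4-(2-methyl-1,3-oxazol-4-yl)buta-1,3-dien-1-yl]-4,4,5,5-tetramethyl-1,3,2-dioxaborolane
Product: 18 ethyl (3S,4S,5R,6E,8E,10E)-3,5-bis[(tert-butyldimethylsilyl)oxy]-4,6,10-trimethyl-11-(2-methyl-1,3-oxazol-4-yl)undeca-6,8,10-trienoate
Conditions: Pd(PPh3)4 (5 mol %), TlOEt, THF/H2O 3:1, rt, dark
Reagents that add atoms: none
Why: Suzuki–Miyaura coupling proceeds with retention at both alkenes, and thallium ethoxide allows room-temperature transmetalation so the triene should not isomerise and the ethyl ester is inert to ethoxide.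

**Step 11**
Reactants: 18 ethyl (3S,4S,5R,6E,8E,10E)-3,5-bis[(tert-butyldimethylsilyl)oxy]-4,6,10-trimethyl-11-(2-methyl-1,3-oxazol-4-yl)undeca-6,8,10-trienoate
Product: 19 (3S,4S,5R,6E,8E,10E)-3,5-bis[(tert-butyldimethylsilyl)oxy]-4,6,10-trimethyl-11-(2-methyl-1,3-oxazol-4-yl)undeca-6,8,10-trienal
Conditions: DIBAL-H (1.1 equiv), CH2Cl2, −78 °C; aq. Rochelle salt; used directly
Reagents that add atoms: none
Why: DIBAL half-reduction of a β-silyloxy ester at −78 °C should stop at the aldehyde level because the carbonyl is released only on work-up.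

**Step 12**
Reactants: 20 methyl (R)-3-hydroxy-2-methylpropanoate
Product: 21 methyl (R)-3-[(tert-butyldimethylsilyl)oxy]-2-methylpropanoate
Conditions: TBSCl, imidazole, DMF, rt
Reagents that add atoms: tert-butyldimethylsilyl chloride, CC(C)(C)[Si](C)(C)Cl
Why: standard silylation of a primary alcohol under conditions that do not epimerise the α-centre.

**Step 13**
Reactants: 21 methyl (R)-3-[(tert-butyldimethylsilyl)oxy]-2-methylpropanoate
Product: 22 (R)-3-[(tert-butyldimethylsilyl)oxy]-2-methylpropanal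
Conditions: DIBAL-H (1.05 equiv), CH2Cl2, −78 °C; aq. Rochelle salt; used directly
Reagents that add atoms: none
Why: low-temperature DIBAL half-reduction of the Roche ester derivative gives the configurationally labile aldehyde without epimerisation if it is used at once.

**Step 14**
Reactants: 23 methyl (E)-but-2-enoate
Product: 25 [(1-methoxybuta-1,3-dien-1-yl)oxy]trimethylsilane, via lithium dienolate 24 (not isolated)
Conditions: LDA (commercial solution), DMPU, THF, −78 °C; then TMSCl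
Reagents that add atoms: chlorotrimethylsilane, C[Si](C)(C)Cl
Why: γ-deprotonation of the crotonate and O-silylation of the dienolate give the silyl ketene acetal, whose acetal geometry is of no consequence.

**Step 15**
Reactants: 22 (R)-3-[(tert-butyldimethylsilyl)oxy]-2-methylpropanal; 25 [(1-methoxybuta-1,3-dien-1-yl)oxy]trimethylsilane
Product: 26 methyl (2E,5R,6R)-7-[(tert-butyldimethylsilyl)oxy]-5-hydroxy-6-methylhept-2-enoate
Conditions: BF3·OEt2, CH2Cl2/Et2O 9:1, −78 °C
Reagents that add atoms: none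
Why: vinylogous Mukaiyama aldol at the γ-carbon gives the E enoate, and since BF3 cannot chelate, the α-methyl aldehyde should react in the Felkin–Anh mode to give the 5,6-syn (5R) alcohol.

**Step 16**
Reactants: 26 methyl (2E,5R,6R)-7-[(tert-butyldimethylsilyl)oxy]-5-hydroxy-6-methylhept-2-enoate
Product: 27 methyl (2E,5R,6R)-5,7-bis[(tert-butyldimethylsilyl)oxy]-6-methylhept-2-enoate
Conditions: TBSOTf, 2,6-lutidine, CH2Cl2, −78 °C
Reagents that add atoms: tert-butyldimethylsilyl triflate, CC(C)(C)[Si](C)(C)OS(=O)(=O)C(F)(F)F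
Why: silylation of the secondary alcohol under non-nucleophilic basic conditions that leave the enoate alone.

**Step 17**
Reactants: 27 methyl (2E,5R,6R)-5,7-bis[(tert-butyldimethylsilyl)oxy]-6-methylhept-2-enoate
Product: 28 methyl (2E,5R,6R)-5-[(tert-butyldimethylsilyl)oxy]-7-hydroxy-6-methylhept-2-enoate
Conditions: HF·pyridine, pyridine, THF, 0 °C
Reagents that add atoms: none
Why: buffered HF·pyridine cleaves a primary TBS ether much faster than a secondary one, and the acidic medium avoids silyl migration.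

**Step 18**
Reactants: 28 methyl (2E,5R,6R)-5-[(tert-butyldimethylsilyl)oxy]-7-hydroxy-6-methylhept-2-enoate
Product: 29 methyl (2E,5R,6S)-5-[(tert-butyldimethylsilyl)oxy]-6-methyl-7-oxohept-2-enoate
Conditions: Dess–Martin periodinane, NaHCO3, CH2Cl2, 0 °C → rt; used directly
Reagents that add atoms: none
Why: buffered Dess–Martin oxidation gives the α-methyl aldehyde without epimerising C6 (the descriptor changes only through CIP priorities).

**Step 19**
Reactants: 29 methyl (2E,5R,6S)-5-[(tert-butyldimethylsilyl)oxy]-6-methyl-7-oxohept-2-enoate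
Product: 30 methyl (2E,5R,6R,7E)-5-[(tert-butyldimethylsilyl)oxy]-8-iodo-6-methylocta-2,7-dienoate
Conditions: CHI3, CrCl2, THF/dioxane, 0 °C → rt
Reagents that add atoms: iodoform, IC(I)I
Why: Takai iodo-olefination is E-selective for α-branched aldehydes and non-basic, so C6 and the enoate should survive.

**Step 20**
Reactants: 30 methyl (2E,5R,6R,7E)-5-[(tert-butyldimethylsilyl)oxy]-8-iodo-6-methylocta-2,7-dienoate; 31 propyne
Product: 32 methyl (2E,5R,6R,7E)-5-[(tert-butyldimethylsilyl)oxy]-6-methylundeca-2,7-dien-9-ynoate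
Conditions: Pd(PPh3)2Cl2 (3 mol %), CuI (6 mol %), Et3N, THF, propyne solution, rt
Reagents that add atoms: none
Why: Sonogashira coupling of the alkenyl iodide with retention of the E geometry gives the conjugated enyne.

**Step 21**
Reactants: 32 methyl (2E,5R,6R,7E)-5-[(tert-butyldimethylsilyl)oxy]-6-methylundeca-2,7-dien-9-ynoate; 19 (3S,4S,5R,6E,8E,10E)-3,5-bis[(tert-butyldimethylsilyl)oxy]-4,6,10-trimethyl-11-(2-methyl-1,3-oxazol-4-yl)undeca-6,8,10-trienal
Product: 34 methyl (2E,5R,6R,7E,9E,11RS,13S,14S,15R,16E,18E,20E)-5,13,15-tris[(tert-butyldimethylsilyl)oxy]-11-hydroxy-6,10,14,16,20-pentamethyl-21-(2-methyl-1,3-oxazol-4-yl)henicosa-2,7,9,16,18,20-hexaenoate, via diethylborinate 33 (not isolated)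
Conditions: Ni(cod)2 (15 mol %), PCyp3 (30 mol %), Et3B (2.5 equiv), EtOAc, rt, argon, slow addition of 32 (1.3 equiv); aq. NaHCO3
Reagents that add atoms: none
Why: Ni(0) binds the alkyne of 32 and the aldehyde of 19 and cyclises oxidatively to an oxanickelacyclopentene in which the C10–C11 bond is made; Et3B opens the Ni–O bond and passes an ethyl group to nickel, β-hydride elimination (ethene) and C9–H reductive elimination then release borinate 33, which aqueous work-up hydrolyses to 34. The closest known reaction type is the nickel-catalysed, alkene-directed reductive coupling of conjugated 1,3-enynes with aliphatic aldehydes (Ni(cod)2, trialkylphosphine, Et3B). No ring of the product is closed, the five-membered nickelacycle being transient. C11 is the only new stereocentre and is not reliably controlled here, because the nearest centre, C13, is β to the carbonyl and bears a non-chelating silyl ether; both epimers are therefore accepted and converged in steps 22 and 23. The step needs regioselectivity (C–C bond at C10, the alkyne carbon remote from the alkene), secured by the C7=C8 alkene, which binds nickel and places it on C9; cis addition of C11 and H across C9≡C10, inherent to the metallacycle, which gives the 9E trisubstituted alkene; and chemoselectivity for the alkyne–aldehyde pair over the enoate and the triene, which rests on the faster oxidative cyclisation of alkynes at phosphine-ligated Ni(0) and on the substituted termini of the triene.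

**Step 22**
Reactants: 34 methyl (2E,5R,6R,7E,9E,11RS,13S,14S,15R,16E,18E,20E)-5,13,15-tris[(tert-butyldimethylsilyl)oxy]-11-hydroxy-6,10,14,16,20-pentamethyl-21-(2-methyl-1,3-oxazol-4-yl)henicosa-2,7,9,16,18,20-hexaenoate
Product: 35 methyl (2E,5R,6R,7E,9E,13S,14S,15R,16E,18E,20E)-5,13,15-tris[(tert-butyldimethylsilyl)oxy]-6,10,14,16,20-pentamethyl-21-(2-methyl-1,3-oxazol-4-yl)-11-oxohenicosa-2,7,9,16,18,20-hexaenoate
Conditions: Dess–Martin periodinane, NaHCO3, CH2Cl2, 0 °C
Reagents that add atoms: none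
Why: Dess–Martin oxidation of the only free (dienylic) alcohol converges both C11 epimers on one dienone.

**Step 23**
Reactants: 35 methyl (2E,5R,6R,7E,9E,13S,14S,15R,16E,18E,20E)-5,13,15-tris[(tert-butyldimethylsilyl)oxy]-6,10,14,16,20-pentamethyl-21-(2-methyl-1,3-oxazol-4-yl)-11-oxohenicosa-2,7,9,16,18,20-hexaenoate
Product: 36 methyl (2E,5R,6R,7E,9E,11R,13S,14S,15R,16E,18E,20E)-5,13,15-tris[(tert-butyldimethylsilyl)oxy]-11-hydroxy-6,10,14,16,20-pentamethyl-21-(2-methyl-1,3-oxazol-4-yl)henicosa-2,7,9,16,18,20-hexaenoate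
Conditions: (S)-2-methyl-CBS-oxazaborolidine (0.5 equiv), catecholborane (2 equiv), toluene, −78 °C; MeOH quench
Reagents that add atoms: none
Why: Corey–Bakshi–Shibata reduction, in which the α-methyl dienyl group acts as the large and the C12 methylene as the small ketone substituent, so the (S)-catalyst should deliver hydride 1,2 to give 11R (same sense as acetophenone to the (R)-alcohol), i.e. the 11,13-syn relationship.

**Step 24**
Reactants: 36 methyl (2E,5R,6R,7E,9E,11R,13S,14S,15R,16E,18E,20E)-5,13,15-tris[(tert-butyldimethylsilyl)oxy]-11-hydroxy-6,10,14,16,20-pentamethyl-21-(2-methyl-1,3-oxazol-4-yl)henicosa-2,7,9,16,18,20-hexaenoate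
Product: 37 methyl (2E,5R,6R,7E,9E,11R,13S,14S,15R,16E,18E,20E)-5,11,13,15-tetrahydroxy-6,10,14,16,20-pentamethyl-21-(2-methyl-1,3-oxazol-4-yl)henicosa-2,7,9,16,18,20-hexaenoate
Conditions: HF·pyridine, excess pyridine, THF, 0 °C → rt
Reagents that add atoms: none
Why: pyridine-buffered HF removes all three secondary TBS ethers while keeping the medium mild enough for the dienylic and trienylic alcohols.

**Step 25**
Reactants: 37 methyl (2E,5R,6R,7E,9E,11R,13S,14S,15R,16E,18E,20E)-5,11,13,15-tetrahydroxy-6,10,14,16,20-pentamethyl-21-(2-methyl-1,3-oxazol-4-yl)henicosa-2,7,9,16,18,20-hexaenoate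
Product: 39 (2E,5R,6R,7E,9E,11R,13S,14S,15R,16E,18E,20E)-5,11,13,15-tetrahydroxy-6,10,14,16,20-pentamethyl-21-(2-methyl-1,3-oxazol-4-yl)henicosa-2,7,9,16,18,20-hexaenoic acid, via lithium carboxylate 38 (not isolated)
Conditions: LiOH, THF/MeOH/H2O, 0 °C; then dilute HCl to pH 4–5, 0 °C
Reagents that add atoms: lithium hydroxide, [Li+].[OH-]
Why: mild saponification of the methyl ester, where the 2E geometry rules out lactonisation with the C5 hydroxyl and careful cold acidification should spare the allylic alcohols.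

**Compound list**
1 | 2-methyl-1,3-oxazole-4-carbaldehyde | O=Cc1coc(C)n1 | starting material
2 | 2-(triphenylphosphoranylidene)propanal | CC(C=O)=P(c1ccccc1)(c1ccccc1)c1ccccc1 | starting material
3 | (E)-2-methyl-3-(2-methyl-1,3-oxazol-4-yl)prop-2-enal | O=C/C(C)=C/c1coc(C)n1 | intermediate
4 | 2-[(1E,3E)-3-methyl-4-(2-methyl-1,3-oxazol-4-yl)buta-1,3-dien-1-yl]-4,4,5,5-tetramethyl-1,3,2-dioxaborolane | CC(/C=C/B1OC(C)(C)C(C)(C)O1)=C\c1coc(C)n1 | intermediate
5 | prop-2-yn-1-ol | C#CCO | starting material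
6 | dimethylaluminium (E)-3-(dimethylalumanyl)-2-methylprop-2-en-1-olate (alkenylalane, not isolated) | C[Al](C)OC/C(C)=C/[Al](C)C | intermediate
7 | (E)-3-iodo-2-methylprop-2-en-1-ol | OC/C(C)=C/I | intermediate
8 | (E)-3-iodo-2-methylprop-2-enal | O=C/C(C)=C/I | intermediate
9 | (R)-4-benzyl-3-propanoyl-1,3-oxazolidin-2-one | CCC(=O)N1[C@H](Cc2ccccc2)COC1=O | starting material
10 | (Z)-dibutylboron enolate of 9 (not isolated) | C/C=C(\OB(CCCC)CCCC)N1[C@H](Cc2ccccc2)COC1=O | intermediate
11 | (R)-4-benzyl-3-[(2R,3R,4E)-3-hydroxy-5-iodo-2,4-dimethylpent-4-enoyl]-1,3-oxazolidin-2-one | I/C=C(\C)[C@H](O)[C@@H](C)C(=O)N1[C@H](Cc2ccccc2)COC1=O | intermediate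
12 | (2R,3R,4E)-3-hydroxy-5-iodo-N-methoxy-N,2,4-trimethylpent-4-enamide | I/C=C(\C)[C@H](O)[C@@H](C)C(=O)N(C)OC | intermediate
13 | ethyl acetate | CCOC(C)=O | starting material
14 | lithium 1-ethoxyethen-1-olate (not isolated) | [Li+].[O-]C(=C)OCC | intermediate
15 | ethyl (4R,5R,6E)-5-hydroxy-7-iodo-4,6-dimethyl-3-oxohept-6-enoate | I/C=C(\C)[C@H](O)[C@@H](C)C(=O)CC(=O)OCC | intermediate
16 | ethyl (3S,4S,5R,6E)-3,5-dihydroxy-7-iodo-4,6-dimethylhept-6-enoate | I/C=C(\C)[C@H](O)[C@@H](C)[C@@H](O)CC(=O)OCC | intermediate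
17 | ethyl (3S,4S,5R,6E)-3,5-bis[(tert-butyldimethylsilyl)oxy]-7-iodo-4,6-dimethylhept-6-enoate | I/C=C(\C)[C@H](O[Si](C)(C)C(C)(C)C)[C@@H](C)[C@@H](O[Si](C)(C)C(C)(C)C)CC(=O)OCC | intermediate
18 | ethyl (3S,4S,5R,6E,8E,10E)-3,5-bis[(tert-butyldimethylsilyl)oxy]-4,6,10-trimethyl-11-(2-methyl-1,3-oxazol-4-yl)undeca-6,8,10-trienoate | CC(/C=C/C=C(\C)[C@H](O[Si](C)(C)C(C)(C)C)[C@@H](C)[C@@H](O[Si](C)(C)C(C)(C)C)CC(=O)OCC)=C\c1coc(C)n1 | intermediate
19 | (3S,4S,5R,6E,8E,10E)-3,5-bis[(tert-butyldimethylsilyl)oxy]-4,6,10-trimethyl-11-(2-methyl-1,3-oxazol-4-yl)undeca-6,8,10-trienal | CC(/C=C/C=C(\C)[C@H](O[Si](C)(C)C(C)(C)C)[C@@H](C)[C@@H](O[Si](C)(C)C(C)(C)C)CC=O)=C\c1coc(C)n1 | intermediate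
20 | methyl (R)-3-hydroxy-2-methylpropanoate | COC(=O)[C@H](C)CO | starting material
21 | methyl (R)-3-[(tert-butyldimethylsilyl)oxy]-2-methylpropanoate | COC(=O)[C@H](C)CO[Si](C)(C)C(C)(C)C | intermediate
22 | (R)-3-[(tert-butyldimethylsilyl)oxy]-2-methylpropanal | O=C[C@H](C)CO[Si](C)(C)C(C)(C)C | intermediate
23 | methyl (E)-but-2-enoate | C/C=C/C(=O)OC | starting material
24 | lithium 1-methoxybuta-1,3-dien-1-olate (not isolated; acetal geometry not defined) | [Li+].[O-]C(OC)=CC=C | intermediate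
25 | [(1-methoxybuta-1,3-dien-1-yl)oxy]trimethylsilane (acetal geometry not defined, inconsequential) | C=CC=C(OC)O[Si](C)(C)C | intermediate
26 | methyl (2E,5R,6R)-7-[(tert-butyldimethylsilyl)oxy]-5-hydroxy-6-methylhept-2-enoate | CC(C)(C)[Si](C)(C)OC[C@@H](C)[C@H](O)C/C=C/C(=O)OC | intermediate
27 | methyl (2E,5R,6R)-5,7-bis[(tert-butyldimethylsilyl)oxy]-6-methylhept-2-enoate | CC(C)(C)[Si](C)(C)OC[C@@H](C)[C@H](O[Si](C)(C)C(C)(C)C)C/C=C/C(=O)OC | intermediate
28 | methyl (2E,5R,6R)-5-[(tert-butyldimethylsilyl)oxy]-7-hydroxy-6-methylhept-2-enoate | OC[C@@H](C)[C@H](O[Si](C)(C)C(C)(C)C)C/C=C/C(=O)OC | intermediate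
29 | methyl (2E,5R,6S)-5-[(tert-butyldimethylsilyl)oxy]-6-methyl-7-oxohept-2-enoate | O=C[C@@H](C)[C@H](O[Si](C)(C)C(C)(C)C)C/C=C/C(=O)OC | intermediate
30 | methyl (2E,5R,6R,7E)-5-[(tert-butyldimethylsilyl)oxy]-8-iodo-6-methylocta-2,7-dienoate | I/C=C/[C@@H](C)[C@H](O[Si](C)(C)C(C)(C)C)C/C=C/C(=O)OC | intermediate
31 | propyne | CC#C | starting material
32 | methyl (2E,5R,6R,7E)-5-[(tert-butyldimethylsilyl)oxy]-6-methylundeca-2,7-dien-9-ynoate | CC#C/C=C/[C@@H](C)[C@H](O[Si](C)(C)C(C)(C)C)C/C=C/C(=O)OC | intermediate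
33 | 11-O-diethylboryl ether of 34 (both C11 epimers, not isolated) | CC(/C=C/C=C(\C)[C@H](O[Si](C)(C)C(C)(C)C)[C@@H](C)[C@@H](O[Si](C)(C)C(C)(C)C)CC(OB(CC)CC)/C(C)=C/C=C/[C@@H](C)[C@H](O[Si](C)(C)C(C)(C)C)C/C=C/C(=O)OC)=C\c1coc(C)n1 | intermediate
34 | methyl (2E,5R,6R,7E,9E,11RS,13S,14S,15R,16E,18E,20E)-5,13,15-tris[(tert-butyldimethylsilyl)oxy]-11-hydroxy-6,10,14,16,20-pentamethyl-21-(2-methyl-1,3-oxazol-4-yl)henicosa-2,7,9,16,18,20-hexaenoate | CC(/C=C/C=C(\C)[C@H](O[Si](C)(C)C(C)(C)C)[C@@H](C)[C@@H](O[Si](C)(C)C(C)(C)C)CC(O)/C(C)=C/C=C/[C@@H](C)[C@H](O[Si](C)(C)C(C)(C)C)C/C=C/C(=O)OC)=C\c1coc(C)n1 | intermediate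
35 | methyl (2E,5R,6R,7E,9E,13S,14S,15R,16E,18E,20E)-5,13,15-tris[(tert-butyldimethylsilyl)oxy]-6,10,14,16,20-pentamethyl-21-(2-methyl-1,3-oxazol-4-yl)-11-oxohenicosa-2,7,9,16,18,20-hexaenoate | CC(/C=C/C=C(\C)[C@H](O[Si](C)(C)C(C)(C)C)[C@@H](C)[C@@H](O[Si](C)(C)C(C)(C)C)CC(=O)/C(C)=C/C=C/[C@@H](C)[C@H](O[Si](C)(C)C(C)(C)C)C/C=C/C(=O)OC)=C\c1coc(C)n1 | intermediate
36 | methyl (2E,5R,6R,7E,9E,11R,13S,14S,15R,16E,18E,20E)-5,13,15-tris[(tert-butyldimethylsilyl)oxy]-11-hydroxy-6,10,14,16,20-pentamethyl-21-(2-methyl-1,3-oxazol-4-yl)henicosa-2,7,9,16,18,20-hexaenoate | CC(/C=C/C=C(\C)[C@H](O[Si](C)(C)C(C)(C)C)[C@@H](C)[C@@H](O[Si](C)(C)C(C)(C)C)C[C@@H](O)/C(C)=C/C=C/[C@@H](C)[C@H](O[Si](C)(C)C(C)(C)C)C/C=C/C(=O)OC)=C\c1coc(C)n1 | intermediate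
37 | methyl (2E,5R,6R,7E,9E,11R,13S,14S,15R,16E,18E,20E)-5,11,13,15-tetrahydroxy-6,10,14,16,20-pentamethyl-21-(2-methyl-1,3-oxazol-4-yl)henicosa-2,7,9,16,18,20-hexaenoate | CC(/C=C/C=C(\C)[C@H](O)[C@@H](C)[C@@H](O)C[C@@H](O)/C(C)=C/C=C/[C@@H](C)[C@H](O)C/C=C/C(=O)OC)=C\c1coc(C)n1 | intermediate
38 | lithium salt of 39 (not isolated) | CC(/C=C/C=C(\C)[C@H](O)[C@@H](C)[C@@H](O)C[C@@H](O)/C(C)=C/C=C/[C@@H](C)[C@H](O)C/C=C/C(=O)[O-])=C\c1coc(C)n1.[Li+] | intermediate
39 | (2E,5R,6R,7E,9E,11R,13S,14S,15R,16E,18E,20E)-5,11,13,15-tetrahydroxy-6,10,14,16,20-pentamethyl-21-(2-methyl-1,3-oxazol-4-yl)henicosa-2,7,9,16,18,20-hexaenoic acid | CC(/C=C/C=C(\C)[C@H](O)[C@@H](C)[C@@H](O)C[C@@H](O)/C(C)=C/C=C/[C@@H](C)[C@H](O)C/C=C/C(=O)O)=C\c1coc(C)n1 | target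

**Totals**
Total steps: 25. Longest linear sequence: 14 steps (5 → 39, steps 3–11 and 21–25).

**Steps most likely to fail**

Step 21. The nickel catalyst may be diverted from the alkyne–aldehyde pair: binding or oxidative cyclisation at the triene or the enoate, sequestration by the oxazole nitrogen, or oligomerisation of the alkyne would stall the coupling or erode its chemoselectivity. Fallback: the same bond would be made by a Nozaki–Hiyama–Kishi addition. Enyne 32 would be hydrozirconated (Cp2Zr(H)Cl, THF, rt, zirconium settling on the methyl-bearing C10) and iodinated (I2) to give methyl (2E,5R,6R,7E,9E)-5-[(tert-butyldimethylsilyl)oxy]-10-iodo-6-methylundeca-2,7,9-trienoate F1. F1 would then be added to aldehyde 19 with CrCl2 and catalytic NiCl2 in DMSO, returning to 34 as the C11 epimer pair, from which step 22 continues.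

Step 23. Facial selectivity of hydride delivery may be poor, because the C13 silyloxy stereocentre and the fairly large "small" substituent can work against catalyst control; slow hydroboration of the polyene by the borane is a second concern. Fallback: C11 would be settled at the alcohol level instead. The epimers of 34 would be separated by chromatography; the 11R epimer is 36. The 11S epimer, methyl (2E,5R,6R,7E,9E,11S,13S,14S,15R,16E,18E,20E)-5,13,15-tris[(tert-butyldimethylsilyl)oxy]-11-hydroxy-6,10,14,16,20-pentamethyl-21-(2-methyl-1,3-oxazol-4-yl)henicosa-2,7,9,16,18,20-hexaenoate F2, would be inverted by a Mitsunobu reaction (4-nitrobenzoic acid, PPh3, DIAD, THF, 0 °C) to the 11R 4-nitrobenzoate F3. Methanolysis (K2CO3, MeOH, 0 °C) would then give 36.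

Step 15. Felkin–Anh facial selectivity may be modest with the small dienolate, and the α-centre of 22 may epimerise under the Lewis acid. Fallback: C5 would be set under reagent control. Aldehyde 22 would be allylated with the Re-face-selective antipode of B-allyldiisopinocampheylborane (expected to be the (+)-Ipc reagent from (−)-α-pinene; Et2O, −78 °C, oxidative work-up), matched with Felkin attack, to give (2R,3R)-1-[(tert-butyldimethylsilyl)oxy]-2-methylhex-5-en-3-ol F4. Silylation (TBSOTf, 2,6-lutidine) would give the bis-silyl ether F5, and cross-metathesis with methyl acrylate (Grubbs second-generation catalyst, CH2Cl2, 40 °C) would return to 27.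

**Further compounds**
F1 | step 21 | methyl (2E,5R,6R,7E,9E)-5-[(tert-butyldimethylsilyl)oxy]-10-iodo-6-methylundeca-2,7,9-trienoate | I/C(C)=C/C=C/[C@@H](C)[C@H](O[Si](C)(C)C(C)(C)C)C/C=C/C(=O)OC
F2 | step 23 | methyl (2E,5R,6R,7E,9E,11S,13S,14S,15R,16E,18E,20E)-5,13,15-tris[(tert-butyldimethylsilyl)oxy]-11-hydroxy-6,10,14,16,20-pentamethyl-21-(2-methyl-1,3-oxazol-4-yl)henicosa-2,7,9,16,18,20-hexaenoate | CC(/C=C/C=C(\C)[C@H](O[Si](C)(C)C(C)(C)C)[C@@H](C)[C@@H](O[Si](C)(C)C(C)(C)C)C[C@H](O)/C(C)=C/C=C/[C@@H](C)[C@H](O[Si](C)(C)C(C)(C)C)C/C=C/C(=O)OC)=C\c1coc(C)n1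
F3 | step 23 | methyl (2E,5R,6R,7E,9E,11R,13S,14S,15R,16E,18E,20E)-5,13,15-tris[(tert-butyldimethylsilyl)oxy]-6,10,14,16,20-pentamethyl-21-(2-methyl-1,3-oxazol-4-yl)-11-[(4-nitrobenzoyl)oxy]henicosa-2,7,9,16,18,20-hexaenoate | CC(/C=C/C=C(\C)[C@H](O[Si](C)(C)C(C)(C)C)[C@@H](C)[C@@H](O[Si](C)(C)C(C)(C)C)C[C@@H](OC(=O)c1ccc(cc1)[N+](=O)[O-])/C(C)=C/C=C/[C@@H](C)[C@H](O[Si](C)(C)C(C)(C)C)C/C=C/C(=O)OC)=C\c1coc(C)n1
F4 | step 15 | (2R,3R)-1-[(tert-butyldimethylsilyl)oxy]-2-methylhex-5-en-3-ol | CC(C)(C)[Si](C)(C)OC[C@@H](C)[C@H](O)CC=C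
F5 | step 15 | (2R,3R)-1,3-bis[(tert-butyldimethylsilyl)oxy]-2-methylhex-5-ene | CC(C)(C)[Si](C)(C)OC[C@@H](C)[C@H](O[Si](C)(C)C(C)(C)C)CC=C
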